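**Retrosynthetic overview**
1. Target 18 ⇐ 7β-angelate 8α,9α-diol 15 + acid 16, by site-selective acylation of O8 (C–O).
2. 15 ⇐ cis-epoxy alcohol 13 + angelic acid 14 (C7–O bond by epoxide opening with inversion); 13 ⇐ allylic alcohol 12 (hydroxyl-directed epoxidation).
3. 12 ⇐ enol triflate 10 ⇐ 9α-silyloxy diketone 8 ⇐ diketone 5 (reagent-controlled enolate hydroxylation, C9–O).
4. 5 ⇐ enone 3 by the key new site-selective C8–H to C8=O oxidation; 3 ⇐ (+)-α-longipinene 1 by allylic oxidation.
5. Rings: none is made. The cyclobutane, cyclohexene and cycloheptane rings are bought intact in 1; every strategic bond formed is a C–O bond.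

Assumption: commercial (+)-α-longipinene is the (1R,2S,7R,8R) enantiomer, i.e. the skeleton enantiomer of the target. Longipinane numbering is used (C1 carbonyl, C2=C3, C4 and C11 bridgeheads, C6 the CMe2 carbon, C7–C9 the ring CH2 groups, C10 the quaternary C–Me); at C7–C9, α is the face of the C5–C10 chain turned toward C11 and β the face turned toward C4.

**Step 1**
Reactants: 1 (+)-α-longipinene
Product: 3 longipin-2-en-1-one, via allylic tert-butyl peroxide 2 (not isolated)
Conditions: Rh2(C6H10NO)4 [dirhodium tetrakis(caprolactamate)] (1 mol%), t-BuOOH (5 equiv, 70% aq), K2CO3 (0.5 equiv), CH2Cl2, rt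
Reagents that add atoms: tert-butyl hydroperoxide CC(C)(C)OO
Why: Allylic oxidation of the α-pinene-type alkene (the α-pinene to verbenone reaction type; the peroxyl radical abstracts a C1 hydrogen and the mixed peroxide 2 collapses to the enone) oxidises the only unhindered allylic CH2 and creates no stereocenter.

**Step 2**
Reactants: 3 longipin-2-en-1-one
Product: 5 longipin-2-ene-1,8-dione, via 8-hydroxy ketone 4 (not isolated)
Conditions: slow addition of [Fe((S,S)-CF3-PDP)(MeCN)2](SbF6)2 (25 mol% in total) and H2O2 (5 equiv, 50% aq) to 3 and AcOH (0.5 equiv), MeCN, 0 °C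
Reagents that add atoms: hydrogen peroxide OO
Why: Proposed new method: site-selective methylene oxidation by an electrophilic iron-oxo species (hydrogen-atom abstraction, then hydroxyl rebound to alcohol 4, which is oxidised on to the ketone; closest known reaction type: non-directed Fe(PDP)/H2O2 oxidation of terpenoid methylenes) has not been shown on a bridged cycloheptane or beside such an enone; C8 should be chosen because it is the only ring methylene not next to a quaternary carbon (C7 and C9 are neopentyl), it is the position most remote from the electron-withdrawing enone, the cyclobutane and bridgehead C–H bonds are strong and deactivated, and the β,β-disubstituted enone alkene is electron-poor and shielded; no stereocenter is formed.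

**Step 3**
Reactants: 5 longipin-2-ene-1,8-dione
Product: 8 TES ether 9α-(triethylsilyloxy)longipin-2-ene-1,8-dione, via potassium enolate 6 (not isolated), via potassium alkoxide 7 (not isolated)
Conditions: KN(SiMe3)2 (1.1 equiv), THF, −78 °C; (+)-(camphorsulfonyl)oxaziridine (1.3 equiv), −78 °C; then Et3SiCl (1.5 equiv), −78 to 0 °C
Reagents that add atoms: (+)-(2R,8aS)-(camphorsulfonyl)oxaziridine CC1(C)C2CCC13CS(=O)(=O)N4OC34C2; chlorotriethylsilane CC[Si](Cl)(CC)CC
Why: Davis enolate hydroxylation: the hindered amide base takes a proton from the more open C9 methylene (its neighbour C10 is tied back in the cyclobutane, whereas C7 lies against the gem-dimethyl carbon), the chiral N-sulfonyloxaziridine transfers oxygen to the α-face of enolate 6 under reagent control (the (+)-reagent is taken as the matched enantiomer) to set C9, and alkoxide 7 is silylated in the same flask.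

**Step 4**
Reactants: 8 TES ether 9α-(triethylsilyloxy)longipin-2-ene-1,8-dione
Product: 10 enol triflate 1-oxo-9α-(triethylsilyloxy)longipina-2,7-dien-8-yl trifluoromethanesulfonate, via potassium enolate 9 (not isolated)
Conditions: KN(SiMe3)2 (1.2 equiv), THF, −78 °C; PhNTf2 (1.3 equiv), −78 to 0 °C
Reagents that add atoms: N-phenylbis(trifluoromethanesulfonimide) O=S(=O)(N(c1ccccc1)S(=O)(=O)C(F)(F)F)C(F)(F)F
Why: Kinetic enolisation of the α-silyloxy ketone takes the C7 methylene (C9 is now a shielded methine) and O-sulfonylation of enolate 9 (enol triflate formation) fixes the 7,8-double bond without touching C9.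

**Step 5**
Reactants: 10 enol triflate 1-oxo-9α-(triethylsilyloxy)longipina-2,7-dien-8-yl trifluoromethanesulfonate
Product: 12 allylic alcohol 9α-hydroxylongipina-2,7-dien-1-one, via silyl ether diene 11 (not isolated)
Conditions: Pd(OAc)2 (5 mol%), PPh3 (10 mol%), n-Bu3N (3 equiv), HCO2H (2 equiv), DMF, 60 °C; then PPTS (0.1 equiv), MeOH, rt
Reagents that add atoms: none
Why: Palladium-catalysed formate reduction of the vinyl triflate (oxidative addition, formate decarboxylation to a palladium hydride, reductive elimination) leaves the 7,8-alkene, and mild acid methanolysis of silyl ether 11 frees the allylic alcohol with C9 unchanged.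

**Step 6**
Reactants: 12 allylic alcohol 9α-hydroxylongipina-2,7-dien-1-one
Product: 13 epoxy alcohol 7α,8α-epoxy-9α-hydroxylongipin-2-en-1-one
Conditions: VO(acac)2 (5 mol%), t-BuOOH (1.5 equiv, decane), CH2Cl2, 0 °C to rt
Reagents that add atoms: tert-butyl hydroperoxide CC(C)(C)OO
Why: Hydroxyl-directed vanadium-catalysed epoxidation: the C9 alkoxide bound to vanadium delivers the peroxide oxygen to the alkene face cis to the 9α-OH (syn selectivity is the rule for cycloheptenols), setting C7 and C8, while the electron-poor enone is inert.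

**Step 7**
Reactants: 13 epoxy alcohol 7α,8α-epoxy-9α-hydroxylongipin-2-en-1-one; 14 angelic acid
Product: 15 7β-angeloyloxy-8α,9α-dihydroxylongipin-2-en-1-one
Conditions: Ti(OiPr)4 (1.5 equiv), 14 (3 equiv), benzene, rt to 40 °C
Reagents that add atoms: none
Why: Ti(OiPr)4-mediated opening of a 2,3-epoxy alcohol by a carboxylic acid: titanium bound to the C9 alkoxide and the epoxide oxygen guides the carboxylate to the distal carbon C7 (the C-3 position), which is attacked by SN2 with inversion so that the angelate is 7β and trans to the retained 8α-oxygen, and the neutral conditions keep the Z double bond.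

**Step 8**
Reactants: 15 7β-angeloyloxy-8α,9α-dihydroxylongipin-2-en-1-one; 16 (R)-2-methylbutanoic acid
Product: 18 7β-angeloyloxy-9α-hydroxy-8α-[(R)-2-methylbutanoyloxy]longipin-2-en-1-one, via mixed anhydride 17 (not isolated)
Conditions: 16 (1.3 equiv), 2,4,6-trichlorobenzoyl chloride (1.3 equiv), Et3N (1.5 equiv), toluene, rt; then 15, DMAP (0.3 equiv), 0 °C
Reagents that add atoms: none
Why: Yamaguchi esterification: mixed anhydride 17 acylates the 8-OH because the 9-OH is a neopentyl alcohol pressed against the quaternary C10, and neither the acid stereocenter nor the angelate is affected at 0 °C.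

**Compound list**
1 | (+)-α-longipinene | C1CC[C@@]2(C)[C@@H]3CC=C(C)[C@H]2[C@@H]3C1(C)C | starting material
2 | 1-(tert-butylperoxy)longip-2-ene (C1 epimers) | C1CC[C@@]2(C)[C@@H]3C(OOC(C)(C)C)C=C(C)[C@H]2[C@@H]3C1(C)C | intermediate
3 | longipin-2-en-1-one | C1CC[C@@]2(C)[C@@H]3C(=O)C=C(C)[C@H]2[C@@H]3C1(C)C | intermediate
4 | 8-hydroxylongipin-2-en-1-one (C8 epimers) | C1C(O)C[C@@]2(C)[C@@H]3C(=O)C=C(C)[C@H]2[C@@H]3C1(C)C | intermediate
5 | longipin-2-ene-1,8-dione | C1C(=O)C[C@@]2(C)[C@@H]3C(=O)C=C(C)[C@H]2[C@@H]3C1(C)C | intermediate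
6 | potassium 1-oxolongipina-2,8-dien-8-olate (enolate of 5 toward C9) | C1C([O-])=C[C@@]2(C)[C@@H]3C(=O)C=C(C)[C@H]2[C@@H]3C1(C)C.[K+] | intermediate
7 | potassium alkoxide of 9α-hydroxylongipin-2-ene-1,8-dione | C1C(=O)[C@@H]([O-])[C@@]2(C)[C@@H]3C(=O)C=C(C)[C@H]2[C@@H]3C1(C)C.[K+] | intermediate
8 | 9α-(triethylsilyloxy)longipin-2-ene-1,8-dione | C1C(=O)[C@@H](O[Si](CC)(CC)CC)[C@@]2(C)[C@@H]3C(=O)C=C(C)[C@H]2[C@@H]3C1(C)C | intermediate
9 | potassium 1-oxo-9α-(triethylsilyloxy)longipina-2,7-dien-8-olate (enolate of 8 toward C7) | C1=C([O-])[C@@H](O[Si](CC)(CC)CC)[C@@]2(C)[C@@H]3C(=O)C=C(C)[C@H]2[C@@H]3C1(C)C.[K+] | intermediate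
10 | 1-oxo-9α-(triethylsilyloxy)longipina-2,7-dien-8-yl trifluoromethanesulfonate | C1=C(OS(=O)(=O)C(F)(F)F)[C@@H](O[Si](CC)(CC)CC)[C@@]2(C)[C@@H]3C(=O)C=C(C)[C@H]2[C@@H]3C1(C)C | intermediate
11 | 9α-(triethylsilyloxy)longipina-2,7-dien-1-one | C1=C[C@@H](O[Si](CC)(CC)CC)[C@@]2(C)[C@@H]3C(=O)C=C(C)[C@H]2[C@@H]3C1(C)C | intermediate
12 | 9α-hydroxylongipina-2,7-dien-1-one | C1=C[C@@H](O)[C@@]2(C)[C@@H]3C(=O)C=C(C)[C@H]2[C@@H]3C1(C)C | intermediate
13 | 7α,8α-epoxy-9α-hydroxylongipin-2-en-1-one | O1[C@H]2[C@@H]1[C@@H](O)[C@@]3(C)[C@@H]4C(=O)C=C(C)[C@H]3[C@@H]4C2(C)C | intermediate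
14 | angelic acid, (Z)-2-methylbut-2-enoic acid | C/C=C(/C)C(=O)O | starting material
15 | 7β-angeloyloxy-8α,9α-dihydroxylongipin-2-en-1-one | C/C=C(/C)C(=O)O[C@@H]1[C@@H](O)[C@@H](O)[C@@]2(C)[C@@H]3C(=O)C=C(C)[C@H]2[C@@H]3C1(C)C | intermediate
16 | (R)-2-methylbutanoic acid | CC[C@@H](C)C(=O)O | starting material
17 | (R)-2-methylbutanoic 2,4,6-trichlorobenzoic anhydride | CC[C@@H](C)C(=O)OC(=O)c1c(Cl)cc(Cl)cc1Cl | intermediate
18 | 7β-angeloyloxy-9α-hydroxy-8α-[(R)-2-methylbutanoyloxy]longipin-2-en-1-one (CNP0206166.1) | C/C=C(/C)C(=O)O[C@@H]1[C@@H](OC(=O)[C@H](C)CC)[C@@H](O)[C@@]2(C)[C@@H]3C(=O)C=C(C)[C@H]2[C@@H]3C1(C)C | target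

**Step count and risks**
Total step count: 8. Longest linear sequence: 8 steps (1 to 18).

The three steps most likely to fail:

Step 2 (the proposed new step). The site choice among C7, C8 and C9, and the survival of the enone, are untested. The fallback uses known photochemical hydrogen-atom-transfer oxygenation and sets out from 3. Irradiation (365 nm) of 3 with (nBu4N)4W10O32 (2 mol%) under O2 in MeCN gives 8-hydroperoxylongipin-2-en-1-one F1. PPh3 reduces F1 to alcohol 4, and Dess–Martin periodinane oxidises 4 to 5, where the route is rejoined.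

Step 3. The base may take the C7 proton instead of the C9 proton, or the face selectivity at C9 may be poor; the skeleton itself gives almost no facial bias here, so the result rests on the reagent. The fallback accepts oxygenation at C7 first; it sets out from 5 and comes back at 15.
- KN(SiMe3)2, the matched enantiomer of the oxaziridine and Et3SiCl give 7β-(triethylsilyloxy)longipin-2-ene-1,8-dione F2.
- KN(SiMe3)2 and PhNTf2 then give 1-oxo-7β-(triethylsilyloxy)longipina-2,8-dien-8-yl trifluoromethanesulfonate F3.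
- Pd(OAc)2/PPh3/HCO2H/n-Bu3N reduction gives 7β-(triethylsilyloxy)longipina-2,8-dien-1-one F4.
- PPTS in MeOH gives 7β-hydroxylongipina-2,8-dien-1-one F5.
- Yamaguchi esterification with 14 gives 7β-angeloyloxylongipina-2,8-dien-1-one F6.
- OsO4 (cat.) with N-methylmorpholine N-oxide dihydroxylates the 8,9-alkene anti to the allylic ester (Kishi rule) to give 15.

Step 7. C7 is a neopentyl carbon, so the titanium-guided opening may be slow or may go to C8. The fallback builds O7 by enolate oxidation and O8 by ketone reduction; it sets out from 8 and comes back at 15.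
- KN(SiMe3)2 and the oxaziridine (whichever enantiomer leads to the 7S alcohol) hydroxylate C7 trans to the C9 silyl ether to give 7β-hydroxy-9α-(triethylsilyloxy)longipin-2-ene-1,8-dione F7.
- Yamaguchi esterification with 14 gives 7β-angeloyloxy-9α-(triethylsilyloxy)longipin-2-ene-1,8-dione F8.
- NaBH4 in MeOH at −78 °C reduces only the saturated C8 ketone, from the face anti to the silyl ether, to give 7β-angeloyloxy-8α-hydroxy-9α-(triethylsilyloxy)longipin-2-en-1-one F9.
- PPTS in MeOH then gives 15.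

**Further compounds**
F1 | step 2 | 8-hydroperoxylongipin-2-en-1-one (C8 epimers) | C1C(OO)C[C@@]2(C)[C@@H]3C(=O)C=C(C)[C@H]2[C@@H]3C1(C)C
F2 | step 3 | 7β-(triethylsilyloxy)longipin-2-ene-1,8-dione | CC[Si](CC)(CC)O[C@@H]1C(=O)C[C@@]2(C)[C@@H]3C(=O)C=C(C)[C@H]2[C@@H]3C1(C)C
F3 | step 3 | 1-oxo-7β-(triethylsilyloxy)longipina-2,8-dien-8-yl trifluoromethanesulfonate | CC[Si](CC)(CC)O[C@@H]1C(OS(=O)(=O)C(F)(F)F)=C[C@@]2(C)[C@@H]3C(=O)C=C(C)[C@H]2[C@@H]3C1(C)C
F4 | step 3 | 7β-(triethylsilyloxy)longipina-2,8-dien-1-one | CC[Si](CC)(CC)O[C@@H]1C=C[C@@]2(C)[C@@H]3C(=O)C=C(C)[C@H]2[C@@H]3C1(C)C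
F5 | step 3 | 7β-hydroxylongipina-2,8-dien-1-one | O[C@@H]1C=C[C@@]2(C)[C@@H]3C(=O)C=C(C)[C@H]2[C@@H]3C1(C)C
F6 | step 3 | 7β-angeloyloxylongipina-2,8-dien-1-one | C/C=C(/C)C(=O)O[C@@H]1C=C[C@@]2(C)[C@@H]3C(=O)C=C(C)[C@H]2[C@@H]3C1(C)C
F7 | step 7 | 7β-hydroxy-9α-(triethylsilyloxy)longipin-2-ene-1,8-dione | O[C@@H]1C(=O)[C@@H](O[Si](CC)(CC)CC)[C@@]2(C)[C@@H]3C(=O)C=C(C)[C@H]2[C@@H]3C1(C)C
F8 | step 7 | 7β-angeloyloxy-9α-(triethylsilyloxy)longipin-2-ene-1,8-dione | C/C=C(/C)C(=O)O[C@@H]1C(=O)[C@@H](O[Si](CC)(CC)CC)[C@@]2(C)[C@@H]3C(=O)C=C(C)[C@H]2[C@@H]3C1(C)C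
F9 | step 7 | 7β-angeloyloxy-8α-hydroxy-9α-(triethylsilyloxy)longipin-2-en-1-one | C/C=C(/C)C(=O)O[C@@H]1[C@@H](O)[C@@H](O[Si](CC)(CC)CC)[C@@]2(C)[C@@H]3C(=O)C=C(C)[C@H]2[C@@H]3C1(C)C
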